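**Plan**
1. Retrosynthesis: remove the C18–O angelate and the C15 protecting group, return the C8 carbinol to an 8(17)-alkene and add back a C3 hydroxyl; open rings A and B at C4–C5 and C9–C10; cut the chain at C8–C17 and C7–C8.
2. Enabling feature: the trans-decalin (rings A and B) with C4 (CH3, CH2O), C5, C9 and C10 is the chair–chair fold of a head-to-tail polyprenyl chain. It needs a C3–C4 epoxide, the C5=C10 and C8=C9 alkenes and a silyl group on C17; the (E)-CH2O branch of the epoxide becomes equatorial C18.
3. Forward: geranyl acetate → C18-oxidised (R,R)-epoxide → diene carrying C7; (S)-citronellol → 1,1-dichloroalkene (C8, C9, C11–C16); hydroboration/Suzuki joins C7–C8, a Negishi coupling adds C17 as CH2SiMe3; one Lewis-acid cascade closes ring A, then ring B.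
4. Finish: C3 deoxygenation, epoxidation and hydride opening at C8(17), desilylation, angeloylation of O18, PMB removal.
5. Stereochemistry: C3/C4 from Sharpless epoxidation (D-(−)-tartrate); C5, C9, C10 from the alkene geometries in the cascade; C8 from epoxidation anti to the axial C20 methyl; C13 from (S)-citronellol; the Z-enoate from angelic acid.

Key step: step 12

Remark: labdane numbering (C1–C20) is used for all intermediates, open-chain ones included. The target is read as the ent-labdane (4S,5S,8S,9S,10R,13S) with the C8 hydroxyl equatorial (trans to C20), C17 axial, and the acylated CH2O on the equatorial C4 branch (C18). Geranyl acetate, (S)-citronellol and angelic acid are taken as commercial.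

**Route**

Step 1
Reactants: 1 geranyl acetate
Product: 2 (2E,6E)-8-hydroxygeranyl acetate
Conditions: SeO2 (cat.), t-BuOOH, salicylic acid (cat.), CH2Cl2, rt
Reagents that add atoms: tert-butyl hydroperoxide, CC(C)(C)OO
Why: Riley allylic oxidation (ene reaction then [2,3]-sigmatropic shift) should take place at the electron-rich terminal alkene, away from the acetate-deactivated alkene, and selectively on the (E)-methyl group, so the future C18 oxygen sits trans to the chain.

Step 2
Reactants: 2 (2E,6E)-8-hydroxygeranyl acetate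
Product: 3 (2R,3R)-epoxy alcohol (epoxide at C3–C4, free C18 hydroxyl, acetate at C6)
Conditions: Ti(OiPr)4 (10 mol %), D-(−)-diethyl tartrate (12 mol %), t-BuOOH, 4 Å MS, CH2Cl2, −20 °C
Reagents that add atoms: tert-butyl hydroperoxide, CC(C)(C)OO
Why: Katsuki–Sharpless asymmetric epoxidation is directed by the allylic hydroxyl, so only the C3–C4 alkene reacts, and the D-(−)-tartrate catalyst should give the (2R,3R)-epoxy alcohol from this (E)-2-methyl-2-alken-1-ol (mirror image of the 2S,3S outcome with L-(+)-tartrate), which sets C3 and C4.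

Step 3
Reactants: 3 (2R,3R)-epoxy alcohol
Product: 4 C18 TBS ether of 3
Conditions: TBSCl, imidazole, DMF, 0 °C → rt
Reagents that add atoms: tert-butyldimethylsilyl chloride, CC(C)(C)[Si](C)(C)Cl
Why: Imidazole-mediated silylation of the primary alcohol gives a non-nucleophilic, Lewis-acid-tolerant ether that cannot take part in the later epoxide opening.

Step 4
Reactants: 4 epoxy TBS ether acetate
Product: 5 epoxy TBS ether allylic alcohol (free C6 hydroxyl)
Conditions: K2CO3, MeOH, 0 °C
Reagents that add atoms: none
Why: Carbonate-catalysed transesterification (methanolysis) removes the acetate while the trisubstituted epoxide and the silyl ether are inert to these mild basic conditions.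

Step 5
Reactants: 5 allylic alcohol
Product: 6 (E)-enal (C6 aldehyde)
Conditions: MnO2, CH2Cl2, rt
Reagents that add atoms: none
Why: MnO2 oxidises allylic alcohols chemoselectively to enals under neutral conditions and should leave the epoxide and the (E)-C5=C10 geometry untouched.

Step 6
Reactants: 6 (E)-enal
Product: 7 epoxy diene (C5=C10 and terminal C6=C7)
Conditions: Ph3PCH3Br, KN(SiMe3)2, THF, −78 → 0 °C
Reagents that add atoms: methyltriphenylphosphonium bromide, C[P+](c1ccccc1)(c1ccccc1)c1ccccc1.[Br-]
Why: Wittig methylenation with the non-stabilised ylide turns the aldehyde into a terminal vinyl group (the new carbon is C7) without affecting the epoxide or the (E)-alkene.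

Step 7
Reactants: 8 (S)-citronellol
Product: 9 (S)-citronellyl 4-methoxybenzyl ether
Conditions: NaH, PMBCl, Bu4NI (cat.), THF/DMF, 0 °C → rt
Reagents that add atoms: 4-methoxybenzyl chloride, COc1ccc(CCl)cc1
Why: Williamson etherification protects the future C15 hydroxyl as an ether that can be removed oxidatively at the end, and the C13 stereocentre is not involved.

Step 8
Reactants: 9 (S)-citronellyl PMB ether
Product: 10 (4S)-6-(4-methoxybenzyloxy)-4-methylhexanal
Conditions: OsO4 (cat.), NaIO4, 2,6-lutidine, dioxane/H2O, rt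
Reagents that add atoms: sodium periodate, [Na+].[O-]I(=O)(=O)=O; water, O
Why: Lemieux–Johnson oxidation (catalytic dihydroxylation with in situ periodate cleavage) cuts the only alkene to the aldehyde that becomes C9 and, unlike ozone, spares the electron-rich PMB ring.

Step 9
Reactants: 10 aldehyde
Product: 11 (S)-1,1-dichloroalkene (CCl2 carbon is C8)
Conditions: CBrCl3, PPh3, MeCN, 0 °C → rt
Reagents that add atoms: bromotrichloromethane, ClC(Cl)(Cl)Br
Why: Ramirez-type dichloro-olefination, a Wittig reaction of Ph3P=CCl2 formed in situ from PPh3 and CBrCl3, converts the aldehyde into the 1,1-dichloroalkene.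

Step 10
Reactants: 7 epoxy diene; 11 1,1-dichloroalkene
Product: 13 (Z)-alkenyl chloride (C7–C8 joined; Cl on C8 cis to C11), via B-alkyl-9-BBN 12 (not isolated)
Conditions: 9-BBN, THF, 0 °C → rt; then 11, Pd2(dba)3 (2.5 mol %), Xantphos (5 mol %), K3PO4 (aq.), KF, THF, 65 °C
Reagents that add atoms: none
Why: Anti-Markovnikov hydroboration with 9-BBN should occur at the terminal vinyl group, and the B-alkyl Suzuki–Miyaura coupling then takes place at the C–Cl bond trans to the alkyl chain, where oxidative addition is less hindered, so C7 ends up trans to C11.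

Step 11
Reactants: 13 (Z)-alkenyl chloride
Product: 14 epoxy diene allylsilane (CH2SiMe3 on C8, cis to C11; C18 OTBS; C15 OPMB)
Conditions: Me3SiCH2MgCl, ZnCl2, THF, 0 °C; then 13, Pd(PtBu3)2 (5 mol %), THF/NMP, 50 °C
Reagents that add atoms: (trimethylsilyl)methylmagnesium chloride, C[Si](C)(C)C[Mg]Cl
Why: Negishi coupling of the remaining alkenyl chloride should proceed with retention of alkene geometry under the bulky electron-rich phosphine catalyst, placing CH2SiMe3 cis to C11, and the mild organozinc reagent does not open the epoxide.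

Step 12
Reactants: 14 epoxy diene allylsilane
Product: 15 3-hydroxy-8(17)-ene ent-labdane (C18 OTBS, C15 OPMB)
Conditions: MeAlCl2 (2.5 equiv), CH2Cl2, −78 °C
Reagents that add atoms: none
Why: MeAlCl2 coordinates the epoxide oxygen and the C4–O bond ionises at the tertiary carbon while C5 of the C5=C10 alkene attacks anti to the leaving oxygen, the resulting C10 cation is captured by C9 of the allylsilane, and the β-silyl cation at C8 loses silicon to give only the exocyclic 8(17)-alkene; this is the Lewis-acid epoxy-polyene cyclisation with allylsilane termination. Ring A closes 6-endo at the C5=C10 alkene (C4–C5 bond) and ring B closes 6-endo at the C8=C9 alkene (C9–C10 bond), both through chair transition states. C4 is set by inversion at the Sharpless-derived epoxide carbon with the (E)-CH2OTBS group ending equatorial as C18, C5 and C10 by anti addition across the (E)-C5=C10 alkene (trans ring fusion, C20 axial), and C9 by the geometry of the C8=C9 alkene, which places the C11 chain equatorial; C3 is carried over unchanged and fixes the absolute sense of the fold. The step needs opening at C4 and not at C3 and a single mode of termination: the tertiary against secondary epoxide carbon secures the first, the β-silicon effect the second, and the non-nucleophilic silyl ether on O18 and the remote PMB ether keep oxygen functions from trapping the cations.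

Step 13
Reactants: 15 3-hydroxy-8(17)-ene ent-labdane
Product: 16 O3-phenoxythiocarbonyl derivative of 15
Conditions: PhOC(S)Cl, pyridine, DMAP (cat.), CH2Cl2, rt
Reagents that add atoms: O-phenyl chlorothionoformate, S=C(Cl)Oc1ccccc1
Why: Acylation of the hindered equatorial C3 alcohol under DMAP catalysis gives the thionocarbonate needed for Barton–McCombie deoxygenation, and the absence of a free alkoxide avoids silyl migration from O18 to O3.

Step 14
Reactants: 16 thionocarbonate
Product: 17 3-deoxy-8(17)-ene ent-labdane (C18 OTBS, C15 OPMB)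
Conditions: Bu3SnH, AIBN (cat.), toluene, 100 °C
Reagents that add atoms: none
Why: Barton–McCombie radical deoxygenation, in which the stannyl radical adds to the thiocarbonyl, the C3–O bond fragments to a secondary radical and this is reduced by Bu3SnH, with none of the remaining stereocentres involved.

Step 15
Reactants: 17 8(17)-ene
Product: 18 (8S)-8,17-epoxide (oxygen equatorial, trans to C20)
Conditions: mCPBA, CH2Cl2, 0 °C
Reagents that add atoms: 3-chloroperoxybenzoic acid, OOC(=O)c1cccc(Cl)c1
Why: Prilezhaev epoxidation of the only alkene should occur from the face opposite to the axial C20 methyl group (equatorial attack), giving the spiro-epoxide with oxygen equatorial.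

Step 16
Reactants: 18 8,17-epoxide
Product: 19 8-hydroxy ent-labdane (C18 OTBS, C15 OPMB)
Conditions: LiAlH4, THF, 0 °C → rt
Reagents that add atoms: none
Why: Hydride opens the epoxide by SN2 attack at the unsubstituted C17 methylene, so the C8–O bond and its configuration are kept and C8 becomes the tertiary carbinol with equatorial OH and axial methyl.

Step 17
Reactants: 19 8-hydroxy C18 TBS ether
Product: 20 8,18-diol (C15 OPMB)
Conditions: Bu4NF, THF, rt → 45 °C
Reagents that add atoms: none
Why: Fluoride-mediated desilylation frees the neopentyl C18 hydroxyl while the PMB ether and the tertiary alcohol are unaffected.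

Step 18
Reactants: 20 8,18-diol; 21 angelic acid
Product: 23 18-angelate (C8 OH free; C15 OPMB), via mixed anhydride 22 (not isolated)
Conditions: 21, 2,4,6-Cl3C6H2COCl, Et3N, toluene, rt; then 20, toluene, 80 °C
Reagents that add atoms: none
Why: Yamaguchi esterification through the mixed anhydride should acylate only the primary C18 hydroxyl because the tertiary C8 hydroxyl is too hindered, and leaving out a nucleophilic amine catalyst suppresses the conjugate-addition pathway that would isomerise the angelate to the tiglate.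

Step 19
Reactants: 23 18-angelate PMB ether
Product: 24 target, 18-angeloyloxy-ent-labdane-8,15-diol
Conditions: DDQ, CH2Cl2/pH 7 buffer, 0 °C → rt
Reagents that add atoms: none
Why: Oxidative PMB ether cleavage by DDQ (benzylic hydride abstraction and hydrolysis of the oxocarbenium ion) should release the C15 alcohol without touching the angelate or the tertiary alcohol.

**Compound list**
1 | geranyl acetate, (2E)-3,7-dimethylocta-2,6-dien-1-yl acetate | CC(C)=CCC/C(C)=C/COC(C)=O | starting material
2 | (2E,6E)-8-hydroxy-3,7-dimethylocta-2,6-dien-1-yl acetate | OC/C(C)=C/CC/C(C)=C/COC(C)=O | intermediate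
3 | (2E)-5-[(2R,3R)-3-(hydroxymethyl)-3-methyloxiran-2-yl]-3-methylpent-2-en-1-yl acetate | OC[C@@]1(C)O[C@@H]1CC/C(C)=C/COC(C)=O | intermediate
4 | (2E)-5-{(2R,3R)-3-[(tert-butyldimethylsilyloxy)methyl]-3-methyloxiran-2-yl}-3-methylpent-2-en-1-yl acetate | CC(C)(C)[Si](C)(C)OC[C@@]1(C)O[C@@H]1CC/C(C)=C/COC(C)=O | intermediate
5 | (2E)-5-{(2R,3R)-3-[(tert-butyldimethylsilyloxy)methyl]-3-methyloxiran-2-yl}-3-methylpent-2-en-1-ol | CC(C)(C)[Si](C)(C)OC[C@@]1(C)O[C@@H]1CC/C(C)=C/CO | intermediate
6 | (2E)-5-{(2R,3R)-3-[(tert-butyldimethylsilyloxy)methyl]-3-methyloxiran-2-yl}-3-methylpent-2-enal | CC(C)(C)[Si](C)(C)OC[C@@]1(C)O[C@@H]1CC/C(C)=C/C=O | intermediate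
7 | tert-butyl({(2R,3R)-2-methyl-3-[(3E)-3-methylhexa-3,5-dien-1-yl]oxiran-2-yl}methoxy)dimethylsilane | CC(C)(C)[Si](C)(C)OC[C@@]1(C)O[C@@H]1CC/C(C)=C/C=C | intermediate
8 | (S)-citronellol, (3S)-3,7-dimethyloct-6-en-1-ol | CC(C)=CCC[C@H](C)CCO | starting material
9 | 1-({[(3S)-3,7-dimethyloct-6-en-1-yl]oxy}methyl)-4-methoxybenzene | CC(C)=CCC[C@H](C)CCOCc1ccc(OC)cc1 | intermediate
10 | (4S)-6-(4-methoxybenzyloxy)-4-methylhexanal | O=CCC[C@H](C)CCOCc1ccc(OC)cc1 | intermediate
11 | 1-({[(3S)-7,7-dichloro-3-methylhept-6-en-1-yl]oxy}methyl)-4-methoxybenzene | ClC(Cl)=CCC[C@H](C)CCOCc1ccc(OC)cc1 | intermediate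
12 | 9-[(3E)-6-{(2R,3R)-3-[(tert-butyldimethylsilyloxy)methyl]-3-methyloxiran-2-yl}-4-methylhex-3-en-1-yl]-9-borabicyclo[3.3.1]nonane | CC(C)(C)[Si](C)(C)OC[C@@]1(C)O[C@@H]1CC/C(C)=C/CCB1C2CCCC1CCC2 | intermediate (not isolated)
13 | tert-butyl({(2R,3R)-3-[(3E,7Z,11S)-7-chloro-13-(4-methoxybenzyloxy)-3,11-dimethyltrideca-3,7-dien-1-yl]-2-methyloxiran-2-yl}methoxy)dimethylsilane | CC(C)(C)[Si](C)(C)OC[C@@]1(C)O[C@@H]1CC/C(C)=C/CC/C(Cl)=C/CC[C@H](C)CCOCc1ccc(OC)cc1 | intermediate
14 | tert-butyl({(2R,3R)-3-[(3E,7Z,11S)-13-(4-methoxybenzyloxy)-3,11-dimethyl-7-[(trimethylsilyl)methyl]trideca-3,7-dien-1-yl]-2-methyloxiran-2-yl}methoxy)dimethylsilane | CC(C)(C)[Si](C)(C)OC[C@@]1(C)O[C@@H]1CC/C(C)=C/CC/C(C[Si](C)(C)C)=C/CC[C@H](C)CCOCc1ccc(OC)cc1 | intermediate (key-step precursor)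
15 | (3R,4S,5S,9R,10S,13S)-18-(tert-butyldimethylsilyloxy)-15-(4-methoxybenzyloxy)labd-8(17)-en-3-ol (ent-labdane; 3-OH equatorial, cis to C20; C18 equatorial) | CC(C)(C)[Si](C)(C)OC[C@@]1(C)[C@H](O)CC[C@]2(C)[C@@H]1CCC(=C)[C@H]2CC[C@H](C)CCOCc1ccc(OC)cc1 | intermediate (key-step product)
16 | O-[(3R,4S,5S,9R,10S,13S)-18-(tert-butyldimethylsilyloxy)-15-(4-methoxybenzyloxy)labd-8(17)-en-3-yl] O-phenyl thiocarbonate | CC(C)(C)[Si](C)(C)OC[C@@]1(C)[C@H](OC(=S)Oc3ccccc3)CC[C@]2(C)[C@@H]1CCC(=C)[C@H]2CC[C@H](C)CCOCc1ccc(OC)cc1 | intermediate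
17 | (4S,5S,9R,10S,13S)-18-(tert-butyldimethylsilyloxy)-15-(4-methoxybenzyloxy)labd-8(17)-ene | CC(C)(C)[Si](C)(C)OC[C@@]1(C)CCC[C@]2(C)[C@@H]1CCC(=C)[C@H]2CC[C@H](C)CCOCc1ccc(OC)cc1 | intermediate
18 | (4S,5S,8S,9S,10R,13S)-8,17-epoxy-18-(tert-butyldimethylsilyloxy)-15-(4-methoxybenzyloxy)labdane (epoxide oxygen equatorial, trans to C20) | CC(C)(C)[Si](C)(C)OC[C@@]1(C)CCC[C@]2(C)[C@@H]1CC[C@@]3(CO3)[C@H]2CC[C@H](C)CCOCc1ccc(OC)cc1 | intermediate
19 | (4S,5S,8S,9S,10R,13S)-18-(tert-butyldimethylsilyloxy)-15-(4-methoxybenzyloxy)labdan-8-ol | CC(C)(C)[Si](C)(C)OC[C@@]1(C)CCC[C@]2(C)[C@@H]1CC[C@](C)(O)[C@H]2CC[C@H](C)CCOCc1ccc(OC)cc1 | intermediate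
20 | (4S,5S,8S,9S,10R,13S)-15-(4-methoxybenzyloxy)labdane-8,18-diol | OC[C@@]1(C)CCC[C@]2(C)[C@@H]1CC[C@](C)(O)[C@H]2CC[C@H](C)CCOCc1ccc(OC)cc1 | intermediate
21 | angelic acid, (2Z)-2-methylbut-2-enoic acid | C/C=C(/C)C(=O)O | starting material
22 | (2Z)-2-methylbut-2-enoic 2,4,6-trichlorobenzoic anhydride | C/C=C(/C)C(=O)OC(=O)c1c(Cl)cc(Cl)cc1Cl | intermediate (not isolated)
23 | (4S,5S,8S,9S,10R,13S)-8-hydroxy-15-(4-methoxybenzyloxy)labdan-18-yl (2Z)-2-methylbut-2-enoate | C/C=C(/C)C(=O)OC[C@@]1(C)CCC[C@]2(C)[C@@H]1CC[C@](C)(O)[C@H]2CC[C@H](C)CCOCc1ccc(OC)cc1 | intermediate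
24 | (4S,5S,8S,9S,10R,13S)-8,15-dihydroxylabdan-18-yl (2Z)-2-methylbut-2-enoate (CNP0150844.1) | C/C=C(/C)C(=O)OC[C@@]1(C)CCC[C@]2(C)[C@@H]1CC[C@](C)(O)[C@H]2CC[C@H](C)CCO | target

**Step count**
Total: 19 steps. Longest linear sequence: 16 steps (steps 1–6 and 10–19, from geranyl acetate); the citronellol branch (steps 7–9) joins at step 10.

**Steps most likely to fail**

1. Step 12 (cyclisation). Ionisation at C4 is slowed by the electron-withdrawing silyloxymethyl group. Hydride shift to a C3 ketone, interruption after ring A, protodesilylation of the allylsilane or Lewis-acid loss of the PMB group may then compete. The fallback replaces the cationic cascade by a radical one, which does not feel that inductive effect. It sets out from 13: Negishi coupling with MeZnCl (Pd(PtBu3)2, THF) should give the 8-methyl epoxy diene F1. Cp2TiCl (trivalent titanium, made from Cp2TiCl2 and Mn dust, THF, rt) then opens the epoxide homolytically at C4. The tertiary radical closes ring A and ring B 6-endo, and the C8 radical is trapped by a second titanium centre and loses hydride towards C17. This should give the same 8(17)-alkene, so the route is rejoined at 15. In this mode C4 is no longer set by inversion but in the chair transition state, where the larger CH2OTBS group is expected to stay equatorial; any C4 epimer would have to be separated at the stage of 15.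

2. Step 10 (hydroboration and site-selective Suzuki coupling). Hydroboration may spill into the conjugated diene (allylborane formation), and the palladium step may couple at both C–Cl bonds or lose its trans selectivity. The fallback separates the two events and uses an organozinc nucleophile. It sets out from 7: hydroboration with 9-BBN and oxidative work-up (NaOH, H2O2) should give the homoallylic alcohol F2, and PPh3, I2 and imidazole the iodide F3. Zinc insertion (Zn dust, LiCl, THF) gives the alkylzinc iodide F4. Negishi trans-selective monoalkylation of dichloroalkene 11 (PdCl2(DPEphos), THF/DMF, rt) then leads back to 13.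

3. Step 18 (angeloylation). Z-to-E isomerisation to the tiglate or sluggish acylation of the neopentyl C18 hydroxyl may occur. The fallback builds the Z-enoate on the substrate instead of transferring it. It sets out from 20: esterification with 2-[bis(2,2,2-trifluoroethoxy)phosphoryl]propanoic acid (EDC·HCl, DMAP, CH2Cl2) should give the phosphonate ester F5. Still–Gennari olefination with acetaldehyde (KN(SiMe3)2, 18-crown-6, THF, −78 °C) then forms the (Z)-2-methylbut-2-enoate and returns to 23.

**Further compounds**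
F1 | step 12 | tert-butyl({(2R,3R)-3-[(3E,7E,11S)-13-(4-methoxybenzyloxy)-3,7,11-trimethyltrideca-3,7-dien-1-yl]-2-methyloxiran-2-yl}methoxy)dimethylsilane | CC(C)(C)[Si](C)(C)OC[C@@]1(C)O[C@@H]1CC/C(C)=C/CC/C(C)=C/CC[C@H](C)CCOCc1ccc(OC)cc1
F2 | step 10 | (3E)-6-{(2R,3R)-3-[(tert-butyldimethylsilyloxy)methyl]-3-methyloxiran-2-yl}-4-methylhex-3-en-1-ol | CC(C)(C)[Si](C)(C)OC[C@@]1(C)O[C@@H]1CC/C(C)=C/CCO
F3 | step 10 | tert-butyl({(2R,3R)-3-[(3E)-6-iodo-3-methylhex-3-en-1-yl]-2-methyloxiran-2-yl}methoxy)dimethylsilane | CC(C)(C)[Si](C)(C)OC[C@@]1(C)O[C@@H]1CC/C(C)=C/CCI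
F4 | step 10 | [(3E)-6-{(2R,3R)-3-[(tert-butyldimethylsilyloxy)methyl]-3-methyloxiran-2-yl}-4-methylhex-3-en-1-yl]zinc iodide | CC(C)(C)[Si](C)(C)OC[C@@]1(C)O[C@@H]1CC/C(C)=C/CC[Zn]I
F5 | step 18 | (4S,5S,8S,9S,10R,13S)-8-hydroxy-15-(4-methoxybenzyloxy)labdan-18-yl 2-[bis(2,2,2-trifluoroethoxy)phosphoryl]propanoate (both epimers at the phosphonate carbon) | CC(C(=O)OC[C@@]1(C)CCC[C@]2(C)[C@@H]1CC[C@](C)(O)[C@H]2CC[C@H](C)CCOCc1ccc(OC)cc1)P(=O)(OCC(F)(F)F)OCC(F)(F)F
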